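**Retrosynthetic overview**
- Target ⇐ bis-allyl ether of the isoflavan; ring C (the chroman O1–C2 bond) is closed last by an intramolecular Mitsunobu etherification.
- C3–C4 bond ⇐ Evans syn-aldol between the ring-B arylacetyl oxazolidinone and the ring-A benzaldehyde; the benzylic OH is then removed and the auxiliary is reduced off to give the C2 alcohol.
- Ring-A aldehyde ⇐ resorcinol: bis-MOM ether, lithiation/prenylation, lithiation/formylation, then exchange to 4-O-allyl/2-O-TBS.
- Ring-B acid ⇐ 2,4-dihydroxybenzaldehyde: chromene annulation with prenal (pyran ring formed first), O-allylation, one-carbon homologation.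

Assumption: the target is the (3R)-isoflavan exactly as drawn in the SMILES, and (S)-4-benzyl-1,3-oxazolidin-2-one is bought as the single enantiomer.

**Ring-A aldehyde**

Step 1
Reactants: 1 resorcinol
Product: 2 1,3-bis(methoxymethoxy)benzene
Conditions: NaH (2.4 equiv), DMF, 0 °C; MOMCl (2.3 equiv), 0 °C to rt
Reagents that add atoms: chloromethyl methyl ether (MOMCl), COCCl
Why: Williamson-type O-alkylation of the bis-phenoxide installs two MOM ethers that serve as ortho-directing groups for the next two lithiations.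

Step 2
Reactants: 2 1,3-bis(methoxymethoxy)benzene; 3 prenyl bromide
Product: 5 1,3-bis(methoxymethoxy)-2-(3-methylbut-2-en-1-yl)benzene, via aryllithium 4 (not isolated)
Conditions: n-BuLi (1.1 equiv), THF, 0 °C to rt, 1 h; then CuI (10 mol %), 3, −78 °C to rt
Reagents that add atoms: none
Why: Directed ortho-metalation takes place only at C2, flanked by both OMOM groups, and copper-catalysed SN2 allylation of the aryllithium with the primary allylic bromide gives the linear prenyl arene.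

Step 3
Reactants: 5 1,3-bis(methoxymethoxy)-2-(3-methylbut-2-en-1-yl)benzene
Product: 7 2,4-bis(methoxymethoxy)-3-(3-methylbut-2-en-1-yl)benzaldehyde, via aryllithium 6 (not isolated)
Conditions: n-BuLi (1.2 equiv), TMEDA, Et2O, 0 °C, 2 h; DMF (3 equiv), −78 °C to rt; H2O
Reagents that add atoms: N,N-dimethylformamide, CN(C)C=O
Why: A second directed ortho-metalation next to an OMOM group (the two open ortho positions are equivalent) followed by formylation of the aryllithium with DMF fixes the 1-formyl-2,4-dioxy-3-prenyl pattern.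

Step 4
Reactants: 7 2,4-bis(methoxymethoxy)-3-(3-methylbut-2-en-1-yl)benzaldehyde
Product: 8 2,4-dihydroxy-3-(3-methylbut-2-en-1-yl)benzaldehyde
Conditions: HCl (1.25 M in MeOH), 40 °C, 2 h
Reagents that add atoms: none
Why: Acid-catalysed acetal exchange with methanol cleaves both MOM ethers, while the formyl-deactivated ring and the dilute acid keep the prenyl group from cyclising onto a phenol.

Step 5
Reactants: 8 2,4-dihydroxy-3-(3-methylbut-2-en-1-yl)benzaldehyde
Product: 9 4-(allyloxy)-2-hydroxy-3-(3-methylbut-2-en-1-yl)benzaldehyde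
Conditions: allyl bromide (1.05 equiv), K2CO3 (1.0 equiv), acetone, rt
Reagents that add atoms: allyl bromide, C=CCBr
Why: Williamson etherification is selective for the more acidic 4-OH (para to CHO) because the 2-OH is tied up in a hydrogen bond to the formyl group.

Step 6
Reactants: 9 4-(allyloxy)-2-hydroxy-3-(3-methylbut-2-en-1-yl)benzaldehyde
Product: 10 4-(allyloxy)-2-[(tert-butyldimethylsilyl)oxy]-3-(3-methylbut-2-en-1-yl)benzaldehyde
Conditions: TBSOTf (1.3 equiv), 2,6-lutidine (2 equiv), CH2Cl2, 0 °C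
Reagents that add atoms: tert-butyldimethylsilyl triflate, CC(C)(C)[Si](C)(C)OS(=O)(=O)C(F)(F)F
Why: O-Silylation with the reactive silyl triflate overcomes the hindered, hydrogen-bonded 2-OH and gives a group that can later be removed by fluoride without touching the allyl ethers.

**Ring-B imide**

Step 7
Reactants: 11 2,4-dihydroxybenzaldehyde; 12 3-methylbut-2-enal
Product: 14 5-hydroxy-2,2-dimethyl-2H-chromene-6-carbaldehyde, via ortho-quinone methide 13 (not isolated)
Conditions: pyridine, 120 °C (sealed tube), 16 h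
Reagents that add atoms: none
Why: Aldol-type condensation of the enal at C3 (the carbon between the two oxygens) gives the ortho-quinone methide, which closes by oxa-6π electrocyclisation through O-4 because the 2-OH stays hydrogen-bonded to the aldehyde.

Step 8
Reactants: 14 5-hydroxy-2,2-dimethyl-2H-chromene-6-carbaldehyde
Product: 15 5-(allyloxy)-2,2-dimethyl-2H-chromene-6-carbaldehyde
Conditions: allyl bromide (1.5 equiv), K2CO3 (2 equiv), DMF, 60 °C
Reagents that add atoms: allyl bromide, C=CCBr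
Why: Williamson etherification in a dipolar aprotic solvent alkylates the chelated phenol, at a temperature far below that of an aromatic Claisen rearrangement.

Step 9
Reactants: 15 5-(allyloxy)-2,2-dimethyl-2H-chromene-6-carbaldehyde
Product: 16 5-(allyloxy)-6-(2-methoxyethenyl)-2,2-dimethyl-2H-chromene (E/Z mixture)
Conditions: Ph3P(CH2OMe)Cl (1.5 equiv), KOtBu (1.45 equiv), THF, 0 °C; then 15, 0 °C to rt
Reagents that add atoms: (methoxymethyl)triphenylphosphonium chloride, [Cl-].COC[P+](c1ccccc1)(c1ccccc1)c1ccccc1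
Why: Wittig methoxymethylenation adds the one extra carbon as an enol ether, whose geometry is irrelevant.

Step 10
Reactants: 16 5-(allyloxy)-6-(2-methoxyethenyl)-2,2-dimethyl-2H-chromene
Product: 17 [5-(allyloxy)-2,2-dimethyl-2H-chromen-6-yl]acetaldehyde
Conditions: 2 M aq HCl, THF, 40 °C; crude product used at once
Reagents that add atoms: water, O
Why: Acid-catalysed enol ether hydrolysis proceeds under conditions that leave the allyl aryl ether and the chromene double bond intact.

Step 11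
Reactants: 17 [5-(allyloxy)-2,2-dimethyl-2H-chromen-6-yl]acetaldehyde
Product: 18 [5-(allyloxy)-2,2-dimethyl-2H-chromen-6-yl]acetic acid
Conditions: NaClO2, NaH2PO4, 2-methyl-2-butene (excess), t-BuOH/H2O, 0 °C to rt
Reagents that add atoms: sodium chlorite, [Na+].[O-]Cl=O
Why: Pinnick oxidation converts the labile arylacetaldehyde into the acid, with the scavenger alkene intercepting HOCl before it can attack the chromene or allyl olefins.

Step 12
Reactants: 18 [5-(allyloxy)-2,2-dimethyl-2H-chromen-6-yl]acetic acid; 19 (S)-4-benzyl-1,3-oxazolidin-2-one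
Product: 21 (4S)-3-{[5-(allyloxy)-2,2-dimethyl-2H-chromen-6-yl]acetyl}-4-benzyl-1,3-oxazolidin-2-one, via mixed pivalic anhydride 20 (not isolated)
Conditions: PivCl (1.1 equiv), Et3N (2.5 equiv), THF, −20 °C; then LiCl, 19, −20 °C to rt
Reagents that add atoms: none
Why: N-Acylation of the oxazolidinone by the mixed anhydride occurs at the unhindered arylacetyl carbonyl and attaches the chiral auxiliary without touching any stereocentre.

**Coupling and end game**

Step 13
Reactants: 21 (4S)-3-{[5-(allyloxy)-2,2-dimethyl-2H-chromen-6-yl]acetyl}-4-benzyl-1,3-oxazolidin-2-one; 10 4-(allyloxy)-2-[(tert-butyldimethylsilyl)oxy]-3-(3-methylbut-2-en-1-yl)benzaldehyde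
Product: 24 (4S)-3-[(2S,3S)-3-{4-(allyloxy)-2-[(tert-butyldimethylsilyl)oxy]-3-(3-methylbut-2-en-1-yl)phenyl}-2-[5-(allyloxy)-2,2-dimethyl-2H-chromen-6-yl]-3-hydroxypropanoyl]-4-benzyl-1,3-oxazolidin-2-one, via boron Z-enolate 22 (not isolated), via boron aldolate 23 (not isolated)
Conditions: Bu2BOTf (1.2 equiv), i-Pr2NEt (1.4 equiv), CH2Cl2, 0 °C; 10, −78 to 0 °C; pH 7 buffer, MeOH, 30% H2O2, 0 °C
Reagents that add atoms: none
Why: Evans syn-aldol reaction, in which the Z-boron enolate reacts through a closed Zimmerman–Traxler chair on the face away from the benzyl group of the (S)-auxiliary, forms the C3–C4 bond and sets C2 of the acyl chain (the future C3 of the isoflavan) as 2S and the carbinol carbon as 3S.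

Step 14
Reactants: 24 the syn-aldol adduct
Product: 25 (4S)-3-[(2R)-3-{4-(allyloxy)-2-[(tert-butyldimethylsilyl)oxy]-3-(3-methylbut-2-en-1-yl)phenyl}-2-[5-(allyloxy)-2,2-dimethyl-2H-chromen-6-yl]propanoyl]-4-benzyl-1,3-oxazolidin-2-one
Conditions: Et3SiH (8 equiv), BF3·OEt2 (2.5 equiv, Lewis acid promoter), CH2Cl2, −78 to −30 °C
Reagents that add atoms: none
Why: SN1-type ionic deoxygenation works because the benzylic C–OH bond, activated by the para-allyloxy and ortho-silyloxy groups, ionises at low temperature and is reduced by the silane before any alkene is protonated; C2 is not touched and its descriptor changes from S to R only through the CIP priorities.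

Step 15
Reactants: 25 the deoxygenated imide
Product: 26 (2R)-3-{4-(allyloxy)-2-[(tert-butyldimethylsilyl)oxy]-3-(3-methylbut-2-en-1-yl)phenyl}-2-[5-(allyloxy)-2,2-dimethyl-2H-chromen-6-yl]propan-1-ol
Conditions: LiBH4 (2 equiv), H2O (2 equiv), Et2O/THF, 0 °C
Reagents that add atoms: none
Why: Reductive cleavage of the N-acyl oxazolidinone at the exocyclic carbonyl gives the primary alcohol (the future C2) and returns the auxiliary, under conditions mild enough not to epimerise the α-aryl centre.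

Step 16
Reactants: 26 the silyl-protected alcohol
Product: 27 3-(allyloxy)-6-{(2R)-2-[5-(allyloxy)-2,2-dimethyl-2H-chromen-6-yl]-3-hydroxypropyl}-2-(3-methylbut-2-en-1-yl)phenol
Conditions: Bu4NF (1.2 equiv), AcOH (1.2 equiv), THF, 0 °C
Reagents that add atoms: none
Why: Buffered fluoride desilylation frees only the ring-A phenol that must form the chroman, while both allyl ethers stay on.

Step 17
Reactants: 27 the phenol alcohol
Product: 28 (3R)-7-(allyloxy)-3-[5-(allyloxy)-2,2-dimethyl-2H-chromen-6-yl]-8-(3-methylbut-2-en-1-yl)-3,4-dihydro-2H-chromene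
Conditions: PPh3 (1.5 equiv), DIAD (1.5 equiv), THF (0.02 M), 0 °C to rt
Reagents that add atoms: none
Why: Intramolecular Mitsunobu etherification (6-exo-tet attack of the only free phenol on the activated primary alcohol) closes ring C at a carbon that is not the stereocentre, so C3 stays R.

Step 18
Reactants: 28 the bis-allyl isoflavan
Product: 29 (3R)-3-(5-hydroxy-2,2-dimethyl-2H-chromen-6-yl)-8-(3-methylbut-2-en-1-yl)-3,4-dihydro-2H-chromen-7-ol (target, CNP0263294.2)
Conditions: Pd(PPh3)4 (5 mol %), morpholine (10 equiv), THF, rt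
Reagents that add atoms: none
Why: Tsuji–Trost deallylation with zerovalent palladium transfers both allyl groups to morpholine under neutral conditions, which spares the acid-sensitive prenyl phenol and chromene.

**Compound list**
1 | resorcinol | Oc1cccc(O)c1 | starting material
2 | 1,3-bis(methoxymethoxy)benzene | COCOc1cccc(OCOC)c1 | intermediate
3 | prenyl bromide (1-bromo-3-methylbut-2-ene) | CC(C)=CCBr | starting material
4 | [2,6-bis(methoxymethoxy)phenyl]lithium | [Li]c1c(OCOC)cccc1OCOC | intermediate (not isolated)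
5 | 1,3-bis(methoxymethoxy)-2-(3-methylbut-2-en-1-yl)benzene | COCOc1cccc(OCOC)c1CC=C(C)C | intermediate
6 | [2,4-bis(methoxymethoxy)-3-(3-methylbut-2-en-1-yl)phenyl]lithium | [Li]c1ccc(OCOC)c(CC=C(C)C)c1OCOC | intermediate (not isolated)
7 | 2,4-bis(methoxymethoxy)-3-(3-methylbut-2-en-1-yl)benzaldehyde | O=Cc1ccc(OCOC)c(CC=C(C)C)c1OCOC | intermediate
8 | 2,4-dihydroxy-3-(3-methylbut-2-en-1-yl)benzaldehyde | O=Cc1ccc(O)c(CC=C(C)C)c1O | intermediate
9 | 4-(allyloxy)-2-hydroxy-3-(3-methylbut-2-en-1-yl)benzaldehyde | O=Cc1ccc(OCC=C)c(CC=C(C)C)c1O | intermediate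
10 | 4-(allyloxy)-2-[(tert-butyldimethylsilyl)oxy]-3-(3-methylbut-2-en-1-yl)benzaldehyde | O=Cc1ccc(OCC=C)c(CC=C(C)C)c1O[Si](C)(C)C(C)(C)C | intermediate
11 | 2,4-dihydroxybenzaldehyde | O=Cc1ccc(O)cc1O | starting material
12 | 3-methylbut-2-enal (prenal) | CC(C)=CC=O | starting material
13 | 2-hydroxy-3-(3-methylbut-2-en-1-ylidene)-4-oxocyclohexa-1,5-diene-1-carbaldehyde (ortho-quinone methide) | O=CC1=C(O)C(=CC=C(C)C)C(=O)C=C1 | intermediate (not isolated)
14 | 5-hydroxy-2,2-dimethyl-2H-chromene-6-carbaldehyde | CC1(C)C=Cc2c(O1)ccc(C=O)c2O | intermediate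
15 | 5-(allyloxy)-2,2-dimethyl-2H-chromene-6-carbaldehyde | CC1(C)C=Cc2c(O1)ccc(C=O)c2OCC=C | intermediate
16 | 5-(allyloxy)-6-(2-methoxyethenyl)-2,2-dimethyl-2H-chromene (E/Z mixture) | CC1(C)C=Cc2c(O1)ccc(C=COC)c2OCC=C | intermediate
17 | [5-(allyloxy)-2,2-dimethyl-2H-chromen-6-yl]acetaldehyde | CC1(C)C=Cc2c(O1)ccc(CC=O)c2OCC=C | intermediate
18 | [5-(allyloxy)-2,2-dimethyl-2H-chromen-6-yl]acetic acid | CC1(C)C=Cc2c(O1)ccc(CC(=O)O)c2OCC=C | intermediate
19 | (S)-4-benzyl-1,3-oxazolidin-2-one | O=C1N[C@@H](Cc2ccccc2)CO1 | starting material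
20 | [5-(allyloxy)-2,2-dimethyl-2H-chromen-6-yl]acetic pivalic anhydride | CC1(C)C=Cc2c(O1)ccc(CC(=O)OC(=O)C(C)(C)C)c2OCC=C | intermediate (not isolated)
21 | (4S)-3-{[5-(allyloxy)-2,2-dimethyl-2H-chromen-6-yl]acetyl}-4-benzyl-1,3-oxazolidin-2-one | CC1(C)C=Cc2c(O1)ccc(CC(=O)N3C(=O)OC[C@@H]3Cc4ccccc4)c2OCC=C | intermediate
22 | (4S)-3-{(Z)-2-[5-(allyloxy)-2,2-dimethyl-2H-chromen-6-yl]-1-[(dibutylboranyl)oxy]ethenyl}-4-benzyl-1,3-oxazolidin-2-one (boron Z-enolate of 21) | CCCCB(CCCC)O/C(=C\c1ccc2OC(C)(C)C=Cc2c1OCC=C)N3C(=O)OC[C@@H]3Cc4ccccc4 | intermediate (not isolated)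
23 | O-dibutylboranyl aldolate of 24, (2S,3S), (4S)-auxiliary | O=C(N1C(=O)OC[C@@H]1Cc2ccccc2)[C@@H](c3ccc4OC(C)(C)C=Cc4c3OCC=C)[C@H](OB(CCCC)CCCC)c5ccc(OCC=C)c(CC=C(C)C)c5O[Si](C)(C)C(C)(C)C | intermediate (not isolated)
24 | (4S)-3-[(2S,3S)-3-{4-(allyloxy)-2-[(tert-butyldimethylsilyl)oxy]-3-(3-methylbut-2-en-1-yl)phenyl}-2-[5-(allyloxy)-2,2-dimethyl-2H-chromen-6-yl]-3-hydroxypropanoyl]-4-benzyl-1,3-oxazolidin-2-one | O=C(N1C(=O)OC[C@@H]1Cc2ccccc2)[C@@H](c3ccc4OC(C)(C)C=Cc4c3OCC=C)[C@H](O)c5ccc(OCC=C)c(CC=C(C)C)c5O[Si](C)(C)C(C)(C)C | intermediate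
25 | (4S)-3-[(2R)-3-{4-(allyloxy)-2-[(tert-butyldimethylsilyl)oxy]-3-(3-methylbut-2-en-1-yl)phenyl}-2-[5-(allyloxy)-2,2-dimethyl-2H-chromen-6-yl]propanoyl]-4-benzyl-1,3-oxazolidin-2-one | O=C(N1C(=O)OC[C@@H]1Cc2ccccc2)[C@@H](c3ccc4OC(C)(C)C=Cc4c3OCC=C)Cc5ccc(OCC=C)c(CC=C(C)C)c5O[Si](C)(C)C(C)(C)C | intermediate
26 | (2R)-3-{4-(allyloxy)-2-[(tert-butyldimethylsilyl)oxy]-3-(3-methylbut-2-en-1-yl)phenyl}-2-[5-(allyloxy)-2,2-dimethyl-2H-chromen-6-yl]propan-1-ol | OC[C@@H](c1ccc2OC(C)(C)C=Cc2c1OCC=C)Cc3ccc(OCC=C)c(CC=C(C)C)c3O[Si](C)(C)C(C)(C)C | intermediate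
27 | 3-(allyloxy)-6-{(2R)-2-[5-(allyloxy)-2,2-dimethyl-2H-chromen-6-yl]-3-hydroxypropyl}-2-(3-methylbut-2-en-1-yl)phenol | OC[C@@H](c1ccc2OC(C)(C)C=Cc2c1OCC=C)Cc3ccc(OCC=C)c(CC=C(C)C)c3O | intermediate
28 | (3R)-7-(allyloxy)-3-[5-(allyloxy)-2,2-dimethyl-2H-chromen-6-yl]-8-(3-methylbut-2-en-1-yl)-3,4-dihydro-2H-chromene | CC(C)=CCc1c(OCC=C)ccc2c1OC[C@@H](c1ccc3c(c1OCC=C)C=CC(C)(C)O3)C2 | intermediate
29 | (3R)-3-(5-hydroxy-2,2-dimethyl-2H-chromen-6-yl)-8-(3-methylbut-2-en-1-yl)-3,4-dihydro-2H-chromen-7-ol | CC(C)=CCc1c(O)ccc2c1OC[C@@H](c1ccc3c(c1O)C=CC(C)(C)O3)C2 | target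

**Totals**
Total step count: 18. Longest linear sequence: 12 steps (steps 1–6 then 13–18, or equally steps 7–12 then 13–18).

**Three steps most likely to fail**

Step 3 (formylation). The doubly activated benzylic/allylic CH2 of the prenyl group may be deprotonated instead of the ring. The fallback drops lithiation chemistry for ring A. It sets out from 11 and rejoins the route at 8, so steps 1–4 are not needed.
- 11 is alkylated at the non-chelated 4-OH with 3-chloro-3-methylbut-1-yne (K2CO3, KI, CuI cat., acetone, reflux) to give 2-hydroxy-4-[(2-methylbut-3-yn-2-yl)oxy]benzaldehyde F1.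
- Semi-hydrogenation (H2, Pd/CaCO3 poisoned with Pb(OAc)2, quinoline, EtOAc) gives 2-hydroxy-4-[(2-methylbut-3-en-2-yl)oxy]benzaldehyde F2.
- Aromatic Claisen rearrangement (N,N-diethylaniline, 130 °C) moves the allyl unit to C3, the position favoured by the bond fixation of the chelated ring, and gives 8.

Step 13 (aldol). The ortho-silyloxy aldehyde and the ortho-substituted arylacetyl enolate are both hindered, and α-aryl aldolates are prone to retro-aldol. The fallback forms the same C–C bond by auxiliary-controlled enolate alkylation. It sets out from 10 and 18, rejoins at 26, and also bypasses step 14.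
- 10 is reduced (i-Bu2AlH, CH2Cl2, −78 °C) to {4-(allyloxy)-2-[(tert-butyldimethylsilyl)oxy]-3-(3-methylbut-2-en-1-yl)phenyl}methanol F3.
- Appel bromination (PPh3, CBr4, 2,6-lutidine, CH2Cl2, 0 °C) gives 1-(allyloxy)-4-(bromomethyl)-3-[(tert-butyldimethylsilyl)oxy]-2-(3-methylbut-2-en-1-yl)benzene F4, used crude.
- 18 is coupled with commercial (R)-4-benzyl-1,3-oxazolidin-2-one under the step-12 conditions to give (4R)-3-{[5-(allyloxy)-2,2-dimethyl-2H-chromen-6-yl]acetyl}-4-benzyl-1,3-oxazolidin-2-one F5.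
- The sodium Z-enolate of this imide (NaN(SiMe3)2, THF, −78 °C) is alkylated by the bromide on the face away from the benzyl group to give (4R)-3-[(2R)-3-{4-(allyloxy)-2-[(tert-butyldimethylsilyl)oxy]-3-(3-methylbut-2-en-1-yl)phenyl}-2-[5-(allyloxy)-2,2-dimethyl-2H-chromen-6-yl]propanoyl]-4-benzyl-1,3-oxazolidin-2-one F6.
- LiBH4 reduction as in step 15 gives 26.

Step 14 (ionic deoxygenation). The benzylic cation may lose the acidic α-proton to give the α-aryl cinnamoyl imide, which would destroy the stereocentre. It may also be trapped by the neighbouring allyloxy oxygen, or an alkene may be reduced. The fallback is a radical Barton–McCombie deoxygenation that avoids cations and acid. It sets out from 24 and rejoins at 25.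
- 24 is treated with 1,1'-thiocarbonyldiimidazole and DMAP (CH2Cl2, rt) to give the O-(1H-imidazol-1-ylcarbonothioyl) derivative of 24 F7.
- Bu3SnH and AIBN in toluene at 80 °C reduce the stabilised benzylic radical to 25 without touching C2. No 5- or 6-membered radical cyclisation onto the prenyl, chromene or allyl olefins is geometrically available.

**Further compounds**
F1 | step 3 | 2-hydroxy-4-[(2-methylbut-3-yn-2-yl)oxy]benzaldehyde | O=Cc1ccc(OC(C)(C)C#C)cc1O
F2 | step 3 | 2-hydroxy-4-[(2-methylbut-3-en-2-yl)oxy]benzaldehyde | O=Cc1ccc(OC(C)(C)C=C)cc1O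
F3 | step 13 | {4-(allyloxy)-2-[(tert-butyldimethylsilyl)oxy]-3-(3-methylbut-2-en-1-yl)phenyl}methanol | OCc1ccc(OCC=C)c(CC=C(C)C)c1O[Si](C)(C)C(C)(C)C
F4 | step 13 | 1-(allyloxy)-4-(bromomethyl)-3-[(tert-butyldimethylsilyl)oxy]-2-(3-methylbut-2-en-1-yl)benzene | BrCc1ccc(OCC=C)c(CC=C(C)C)c1O[Si](C)(C)C(C)(C)C
F5 | step 13 | (4R)-3-{[5-(allyloxy)-2,2-dimethyl-2H-chromen-6-yl]acetyl}-4-benzyl-1,3-oxazolidin-2-one | CC1(C)C=Cc2c(O1)ccc(CC(=O)N3C(=O)OC[C@H]3Cc4ccccc4)c2OCC=C
F6 | step 13 | (4R)-3-[(2R)-3-{4-(allyloxy)-2-[(tert-butyldimethylsilyl)oxy]-3-(3-methylbut-2-en-1-yl)phenyl}-2-[5-(allyloxy)-2,2-dimethyl-2H-chromen-6-yl]propanoyl]-4-benzyl-1,3-oxazolidin-2-one | O=C(N1C(=O)OC[C@H]1Cc2ccccc2)[C@@H](c3ccc4OC(C)(C)C=Cc4c3OCC=C)Cc5ccc(OCC=C)c(CC=C(C)C)c5O[Si](C)(C)C(C)(C)C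
F7 | step 14 | O-{(1S,2S)-1-{4-(allyloxy)-2-[(tert-butyldimethylsilyl)oxy]-3-(3-methylbut-2-en-1-yl)phenyl}-2-[5-(allyloxy)-2,2-dimethyl-2H-chromen-6-yl]-3-[(4S)-4-benzyl-2-oxo-1,3-oxazolidin-3-yl]-3-oxopropyl} 1H-imidazole-1-carbothioate | O=C(N1C(=O)OC[C@@H]1Cc2ccccc2)[C@@H](c3ccc4OC(C)(C)C=Cc4c3OCC=C)[C@H](OC(=S)n6ccnc6)c5ccc(OCC=C)c(CC=C(C)C)c5O[Si](C)(C)C(C)(C)C
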